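The winter flask cannot have stopped for want of first end groups: 0.80 M were charged, and its links level off at 77.9% of that.

in all of them: first end groups 0.80 M

|  | second end groups | one-sided end groups | temperature | remark | time |
|---|---|---|---|---|---|
| winter | 0.76 M | 0.016 M | 100 °C | the very flask that is asked about, followed so far |  |
| dusk | 0.76 M | 0.016 M | 95 °C | run made earlier |  |
| flask | 0.760 M | 0.0160 M | 100 °C |  | 50 min |

- winter (time / min: links / %): 8.00: 70.2; 15.0: 75.4; 25.0: 78.1; 30.0: 77.7; 40.0: 77.6; 50.0: 78.1
- dusk (time / min: links / %): 8.00: 65.7; 15.0: 74.0; 25.0: 78.1; 30.0: 78.3; 40.0: 79.2; 50.0: 78.3

(each reading ± 0.5 percentage points)

- links that was removed still counts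
- on the list of suspects stand: second end groups -> decomposed reagent; first end groups + second end groups -> links; first end groups + one-sided end groups -> capped ends
- additions bring no volume worth counting

- amber: at 50 min raise the temperature by 15 K, then wait 1.5 h
- violet: at 50 min add second end groups, 100% of the amount charged, then wait 1.5 h
- green: change nothing and wait 1.5 h more
- red: at 50 min take out 90% of the links then present, then wait 1.5 h

* links, in percent of the first end groups first charged, at 50 min
* the remedy with the largest gain of links, or "none" below 2 percentage points (amber / violet / green / red / none)
* links present, with what was taken out counted in, in percent of the first end groups first charged, after violet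
* links present, with what was taken out counted in, in percent of the first end groups first charged, after green

Read the two runs column against column. At 8.00 min the winter run stands higher than the dusk run, 70.2% against 65.7%. But from 25.0 min on, the dusk readings average 78.5%, and each reading is good to 0.5 percentage points. So the warmer run climbs sooner, yet the two levels differ by 0.6 points.

Now we keep the books for the winter flask. One-sided end groups can cap 0.0160 M of first end groups, so 0.784 M stay open to linking. The links hold 0.623 M, so 0.161 M stand unused. Of the second end groups charged, 0.137 M are not in links, and the list of suspects gives them one other exit: decomposition. The links stay level from 25.0 min on with 0.161 M of first end groups standing by, so we take that whole amount as decomposed, which is our judgement and not a measurement.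

A second end group has two exits. Linking goes as [first end groups] times [second end groups], and decomposing goes as [second end groups], so [second end groups] cancels from the ratio. Links made per group decomposed are then [first end groups]/K, the selectivity factor. Taking capping as over at the start and summing while [first end groups] falls, the amount decomposed is K ln(start/end). So the winter readings give K = 0.0865 M at 100 °C: the break-even concentration, the [first end groups] at which, at that temperature, a second end group is as likely to link as to decompose.

Waiting, heating or taking out links adds no second end groups, so our reckoning keeps the level where it is. Adding 0.760 M of second end groups, as violet does, to a flask with 0.161 M of first end groups unused leaves, by the same rule, 1.59 × 10⁻⁴ M of those first end groups. Links then reach 98.0%, and 1.5 h is longer than the 25.0 min of the first climb.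

The forecast gave 77.9% now, violet as the remedy, 98% after it and 78% after waiting, holding that “the second end groups are probably exhausted by decomposition”.

The flask gives 78.0% now, violet with a gain of 20 points, 98.0% after it and 78.0% after waiting.

    second end groups → decomposed reagent (k = 8.50 × 10⁻⁴ s⁻¹, Ea = 119 kJ mol⁻¹)
    first end groups + second end groups → links (k = 0.00990 M⁻¹ s⁻¹, Ea = 86.0 kJ mol⁻¹)
    first end groups + one-sided end groups → capped ends (k = 0.0660 M⁻¹ s⁻¹, Ea = 59.0 kJ mol⁻¹)
    (constants at 100 °C)

In this flask, the rate at which linking uses second end groups, over the rate at which decomposing uses them, is 9.3 at the start and 5.5 at 1.54 min; the 20.0% of first end groups left at 50.0 min, set against the K of 0.0865 M read from the winter run, puts it near 1.85, with 0.021% of the charged second end groups still there. In the neighbour flask charged with 2.0 M of first end groups, where 63% of them remain at 50.0 min, K ln(start/end) gives 0.0393 M decomposed, and that flask holds 0.0388 M of decomposed reagent.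

All runs are simulated for an exercise; scatter was added.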